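At one temperature the fraction of starting material left after a given time did not move with the charges: Tuesday's run and Wednesday's run differ in both charges, yet at 6.00 d they read 16.4 % and 16.2 %. So we work with the fraction left, which falls first order on one clock per temperature. Starting material opens to the open intermediate, partner turns into the second intermediate, the two join to target, and target goes on to over-reaction product.

| flask | starting material | partner | temperature | remark | time |
|---|---|---|---|---|---|
| Tuesday's | 0.17 M | 0.175 M | −30 °C | run made earlier |  |
| Thursday's | 0.38 M | 0.175 M | −8 °C | run made earlier |  |
| Wednesday's | 0.25 M | 0.087 M | −30 °C | run made earlier |  |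
| blue | 0.25 M | 0.175 M | −20 °C |  | 6.0 d |
| grey | 0.25 M | 0.175 M | 0 °C |  | 6.0 d |
| ochre | 0.25 M | 0.175 M | −40 °C |  | 6.0 d |

Tuesday's run (percent of the starting material charged)

| time / d | target / % | starting material / % |
|---|---|---|
| 0.417 | 0.8 | 88.2 |
| 0.833 | 0.8 | 78.1 |
| 1.67 | 1.0 | 60.4 |
| 3.00 | 1.2 | 41.1 |
| 6.00 | 4.8 | 16.4 |

Thursday's run (percent of the starting material charged)

| time / h | target / % | starting material / % |
|---|---|---|
| 4.00 | 0.6 | 23.7 |
| 12.0 | 7.3 | 1.4 |
| 20.0 | 9.1 | 0.3 |
| 30.0 | 8.2 | 0 |
| 48.0 | 3.5 | 0.7 |

Wednesday's run (percent of the starting material charged)

| time / d | target / % | starting material / % |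
|---|---|---|
| 0.417 | 0.1 | 88.5 |
| 0.833 | 0.6 | 77.8 |
| 1.67 | 0.4 | 60.4 |
| 3.00 | 1.1 | 41.2 |
| 6.00 | 2.4 | 16.2 |

(standard deviation of a reading: 0.5 percentage points)

- target is meant together with its crystals
- solid, in amounts per volume of the solution: crystals
- the analysis behind the earlier runs scatters by 0.5 percentage points, standard deviation
- steps under discussion: starting material -> open intermediate; partner -> second intermediate; open intermediate + second intermediate -> target; target -> over-reaction product; crystals <-> target

1. which flask leads in amount of target, in percent of the starting material charged ("all alike" within 1.5 percentage points) (blue / grey / ochre / all alike)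
2. how much target is there at the end, in percent of the starting material charged: blue
3. how much target is there at the end, in percent of the starting material charged: grey
4. how much target is there at the end, in percent of the starting material charged: ochre

Tuesday's last reading gives a clock of 0.301 /d at −30 °C, and Thursday's first gives 8.64 /d at −8 °C. Together they give how steeply the clock rises with temperature, the activation energy of the opening, 81.8 kJ/mol.

Take blue in slow motion. Its clock is 1.49 /d, a half-life of 0.465 d. At first starting material opens and target barely shows: Thursday held 0.6 % target at 4.00 h, with 23.7 % starting material left. In the middle the open intermediate meets second intermediate; Wednesday's run, with half the partner charge of Tuesday's but more starting material, read half of Tuesday's target at 6.00 d, a ratio of two scattered readings. At the end blue has 0.0132 % starting material left by our reckoning, and if the later steps keep pace, its 6.0 d equal 24.8 h on Thursday's clock. That lies later than the time of Thursday's highest reading, 9.1 %, so we expect blue to have lost target to over-reaction product.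

Ochre, with 72.7 % starting material left by our reckoning, reaches 0.886 h on Thursday's clock, earlier than Thursday's first reading. Grey reaches 427 h, far beyond Thursday's last, which had dropped to 3.5 %. We therefore commit to blue leading, with about 9.1 %.

The forecast also names blue, but puts blue higher than our figure, at 15 %, with 0.3 % for grey and 0.2 % for ochre, noting that “over-reaction is substantial”.

The flasks give 15.4 % in blue, 0.0125 % in grey and 0.0730 % in ochre, so blue leads.

    starting material → open intermediate (k = 0.0620 /h, Ea = 82.0 kJ/mol)
    partner → second intermediate (k = 0.0150 /h, Ea = 87.0 kJ/mol)
    open intermediate + second intermediate → target (k = 0.0600 /M/h, Ea = 60.0 kJ/mol)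
    target → over-reaction product (k = 0.0160 /h, Ea = 94.0 kJ/mol)
    crystals ⇌ target, rate k5*(cs5 - [target]) while solid is left; crystals form when [target] > cs5 (solubility = 0.0870 M, k = 8.50 /h)
    (constants at −20 °C)

Against our reckoning, the flasks hold 0.0133 % starting material in blue and 72.9 % in ochre, so the clock held, while blue's target came out above Thursday's reading: Thursday's curve gave the place, not the height. The same activation energy puts a repeat of ochre at −25 °C on a clock of 0.681 /d, so 1.68 % starting material left after 6.0 d; that repeat holds 1.70 %. Grey's low target comes from the loss of target to over-reaction product: without that step grey holds 69.9 % target, not 0.0125 %.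

(Readings and results come from a simulation with made-up constants; the scatter is artificial.)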